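## The problem

Compound 30 is a 2,2,6-trisubstituted 2,3,4,7-tetrahydrooxepine (ring atoms O1, C2, C3, C4, C5=C6, C7). C2 carries a free carboxylic acid and a 2-(2,5-dihydroxyphenyl)-2-oxoethyl arm, and C6 carries an (E)-4-methylpent-3-enyl chain that ends in a p-coumarate ester. C2 is the only stereocentre, a fully substituted carbon bonded to the ring oxygen. No second centre can induce it, so its S configuration must come from the chiral pool and be in place before the ring is closed. The seven-membered ether is the structural difficulty: O1 sits on a tertiary carbon flanked by two carbonyl-bearing groups, so the ether bond is better made intermolecularly and the ring closed through a C–C bond. Two trisubstituted alkenes need fixed geometry, the ring alkene (C4 and C7 cis) and the E side-chain alkene. The molecule is fragile in several ways: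

- the ketone is β to O1, so base can open the ring by β-elimination;
- the free hydroquinone oxidises under basic, aerobic conditions;
- the allylic coumarate and the allylic ether C7–O1 can ionise under strong acid;
- the cinnamate alkene rules out hydrogenolytic deprotection.

The feature that opens the ring synthesis is the C4–C5 bond. C3–C4 is what anti-Markovnikov hydroboration of a vinyl group on C2 gives, and C5 with its cis neighbour C7 is exactly a (Z)-iodoalkene O–C7H2–C6(R)=C5H–I. The ring can therefore be closed by an sp3–sp2 coupling that does not have to create the double bond.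

## Retrosynthesis

**Unmasking (30 ⇐ 29 ⇐ 28).** Only O–C bonds of protecting groups are cut. The hydroquinone is released last and under acid, from bis(methoxymethyl) ether 29, so the free hydroquinone never meets base. The acid in 29 comes from the 2-(trimethylsilyl)ethyl ester 28, which is cleaved by fluoride while the hydroquinone is still masked. Hydrogenolysis and saponification are excluded by the cinnamate and the β-alkoxy ketone.

**Coumarate ester (28 ⇐ 26 + 27).** The ester C–O bond of the side chain is cut to the primary allylic alcohol 26 and unprotected p-coumaric acid 27. Redox esterification is chosen over acylation because the carboxylic acid is far more acidic than the phenol, so 27 needs no protecting group. Alcohol 26 comes from silyl ether 25. The coumarate is attached after the aryl ketone because it would not survive an aryllithium.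

**Aryl ketone (25 ⇐ 21 + 23).** The acyl–aryl bond is cut to the N-methoxy-N-methylamide 21 and the aryllithium 24. Reagent 24 comes from ortho-lithiation of bis(methoxymethyl) ether 23, itself one step from hydroquinone 22. Keeping the carbonyl as an amide until this point has two advantages over carrying the ketone: its α-protons are much less acidic, so O1 is not expelled in the basic steps before it, and the tetrahedral adduct stops at the ketone. The forward step must favour the amide over the hindered ester.

**Ring closure (21 ⇐ 20 ⇐ 19).** The C4–C5 bond of the oxepine is cut. The precursor 19 is acyclic: a vinyl group on C2 and a (Z)-iodoalkene on the ether arm. Hydroboration gives the B-alkylborane 20, which is then coupled within the molecule. Against closing O1–C7 (a seven-membered etherification on a hindered tertiary alcohol) or forming C5=C6 by metathesis (one more carbon to install on C2), this cut uses the shortest handle on C2 and stores the ring-alkene geometry in a stable iodide. No bond to C2 is touched. The descriptor is R in 19 and S in 20 and 21 only because vinyl outranks the amide-bearing methylene and the saturated chain does not.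

**Ether bond (19 ⇐ 9 + 17).** The O1–C7 bond is cut to the tertiary α-hydroxy ester 9 and the primary allylic bromide 17. The hindered ether is thus made with the most reactive electrophile the route offers and before any ring strain is involved. The forward reaction must alkylate a tertiary alkoxide without retro-aldol cleavage; the amide β to the alkoxide makes that cleavage unfavourable.

**Iodide fragment (17 ⇐ 16 ⇐ 14 + 13; 14 ⇐ 12 ⇐ 11 ⇐ 10).** Bromide 17 comes from alcohol 16. In 16 the C6–side-chain bond and the C5–I bond are cut together: anti-carbomagnesiation of propargyl alcohol 13 by Grignard reagent 14, then iodinolysis, gives the Z-iodoalkene in one flask. Reagent 14 comes from silyl ether 12, made from (E)-allylic alcohol 11, the allylic oxidation product of 5-bromo-2-methylpent-2-ene 10. That oxidation sets the E alkene and the oxygen for the coumarate in one step.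

**Stereocentre (9 ⇐ 8 ⇐ 7 ⇐ 4 + 5; 4 ⇐ 2 ⇐ 1).** Ester 9 arises by alcoholysis of dioxolanone 8. The vinyl group of 8 is traced to the aldol adduct 7 of enolate 6 (from amide 4) with acetaldehyde 5, the C4–vinyl bond being the one cut. Amide 4 comes from acid 2 through acid chloride 3, and 2 is the cis tert-butyl dioxolanone of L-malic acid 1. The tert-butyl-bearing acetal carbon keeps the chirality while C2 is trigonal, and the electrophile enters where the hydrogen was, so 1 supplies the S centre of 30 with retention. The amide is made before the aldol addition: a free carboxyl group would capture the new hydroxyl as a γ-lactone, and an amide α-methylene is much less acidic than the ring C–H.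

## Roads not taken

**Alternative 1:** The aryl ring is built last. Two C–C bonds of the benzene ring are cut, leading back to the terminal ynone A1 (the oxepine with a 2-oxobut-3-ynyl arm and the coumarate in place) and 2-methoxyfuran A2. Forward, a [4+2] cycloaddition joins the unsubstituted furan terminus to the alkyne CH and the methoxy-bearing carbon to the acyl-bearing carbon. The oxygen-bridged adduct opens with help from the methoxy group and tautomerises to the 5-hydroxy-2-methoxyphenyl ketone A3.
- Merits: the 1,2,5-pattern follows from the polarity match, and the ring-forming event is thermal and neutral with no organometallic near the ester. In that respect it is better than the addition of 24 to 21.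
- Weak points: it does not address the oxepine, which must still be made by some ring closure. Making A1 needs an ethynyl nucleophile on the same amide, so the amide-versus-ester question is not avoided. The methylene of A1 lies between an ynone and the O1-bearing carbon and is more prone to β-elimination than the aryl ketone. A3 keeps a methyl ether that must be cleaved by a strong boron-based Lewis acid next to an allylic ester and an allylic ether.
- Comparison: the chosen plan buys the ring as 22, attaches it in one step and removes its protecting groups under mild acid. What it has to set against the alternative's neutral conditions is a low-temperature, chemoselective addition, backed by a fallback.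

**Alternative 2:** The ring is closed at C6–C7 by a vinylsilane-terminated oxocarbenium cyclisation. The precursor A4 carries a 2-methoxyethoxymethyl ether on the tertiary oxygen and a (Z)-vinylsilane at C5=C6. A strong Lewis acid ionises the acetal, the silicon-bearing carbon attacks the oxocarbenium carbon, and loss of silicon gives the oxepine thioester A5 with the alkene fixed at C5=C6.
- Merits: the alkene position and geometry are controlled by silicon, no transition metal is needed, and the tertiary oxygen only has to be converted into an acetal. This class of cyclisation has closer precedent for seven-membered cyclic ethers than a ring-closing B-alkyl coupling has, and on that point it is the stronger plan.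
- Weak points: the Lewis acid acts on a substrate that already holds the allylic coumarate and a second, nucleophilic trisubstituted alkene that can compete for the cation. The oxocarbenium ion sits on an oxygen attached to an electron-poor tertiary carbon and is correspondingly unselective. A4 needs a four-carbon chain on C2 ending in a stereodefined trisubstituted vinylsilane, which means either alkylating the hindered dioxolanone enolate with an unactivated electrophile or building the chain in several steps. The thioester and trichloroethyl ester add protecting-group operations.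
- Comparison: the chosen plan answers with near-neutral ring closure, a convergent union through a reactive allylic bromide, and a one-flask synthesis of the fragment that stores the geometry.

**Alternative 3:** The seven-membered ring is made by one-carbon expansion of a six-membered one. The (S)-3,4-dihydro-2H-pyran A6 is dibromocyclopropanated at its enol ether, and silver-assisted solvolytic opening inserts C6, forming C5–C6 and C6–C7. The product is the 6-bromo-7-methoxy oxepine A7 as both C7 epimers.
- Merits: no entropically difficult seven-membered closure is needed, and the C6 bromide allows the side chain to be attached late by cross-coupling, which is more flexible for analogues than the chosen plan.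
- Weak points: the carbene is generated under strongly basic conditions in the presence of a β-alkoxy amide and an ester. The C7 methoxy group must then be removed by ionic reduction through an allylic cation that can transpose. The side chain still has to be joined. The sequence (dihydropyran, cyclopropanation, opening, reduction, coupling) is clearly longer.
- Comparison: the chosen plan installs ring, ring alkene and side chain in one ring-closing event, and pays for this with a less precedented ring size in the coupling.

Key step: step 11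

Remark on the chemistry: adduct 7 is taken as a mixture of both carbinol epimers (that carbon becomes sp2 in step 4), and 1,4-bis(methoxymethoxy)benzene 23 is prepared rather than bought.

## Route

Step 1
Reactants: 1 L-malic acid
Product: 2 2-[(2S,4S)-2-tert-butyl-5-oxo-1,3-dioxolan-4-yl]acetic acid (cis)
Conditions: t-BuCHO, p-TsOH (cat.), H2SO4 (cat.), pentane, reflux, Dean–Stark; recrystallisation
Reagents that add atoms: pivalaldehyde (CC(C)(C)C=O)
Why: Acid-catalysed acetalisation of the α-hydroxy acid unit with water removal; the five-membered acylal is preferred, and the cis isomer is favoured and should be purified by crystallisation, so the acetal carbon stores the configuration of the malic acid centre.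

Step 2
Reactants: 2 2-[(2S,4S)-2-tert-butyl-5-oxo-1,3-dioxolan-4-yl]acetic acid
Product: 4 2-[(2S,4S)-2-tert-butyl-5-oxo-1,3-dioxolan-4-yl]-N-methoxy-N-methylacetamide, via acid chloride 3 (not isolated)
Conditions: (COCl)2, DMF (cat.), CH2Cl2, 0 °C → rt; concentrate; MeNH(OMe)·HCl, pyridine, CH2Cl2, 0 °C
Reagents that add atoms: N,O-dimethylhydroxylamine hydrochloride (CNOC.Cl)
Why: Acid chloride formation and N-acylation of a weakly nucleophilic amine, which the acylal ring should tolerate; the amide is made now so that no carboxyl group can lactonise onto the hydroxyl formed in step 3.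

Step 3
Reactants: 4 2-[(2S,4S)-2-tert-butyl-5-oxo-1,3-dioxolan-4-yl]-N-methoxy-N-methylacetamide; 5 acetaldehyde
Product: 7 2-[(2S,4R)-2-tert-butyl-4-(1-hydroxyethyl)-5-oxo-1,3-dioxolan-4-yl]-N-methoxy-N-methylacetamide (both carbinol epimers), via lithium enolate 6 (not isolated)
Conditions: LiN(SiMe3)2 (1.05 equiv), THF, −78 °C; MeCHO (3 equiv), −78 °C; AcOH, −78 °C
Reagents that add atoms: none
Why: Aldol addition of a dioxolanone enolate with self-regeneration of the stereocentre: the base should remove the ring proton α to the lactone-type carbonyl rather than the much less acidic amide α-proton, and acetaldehyde adds to the enolate face opposite the tert-butyl group, where the hydrogen was, so the configuration is retained (the descriptor becomes R by priority only).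

Step 4
Reactants: 7 2-[(2S,4R)-2-tert-butyl-4-(1-hydroxyethyl)-5-oxo-1,3-dioxolan-4-yl]-N-methoxy-N-methylacetamide
Product: 8 2-[(2S,4R)-2-tert-butyl-4-ethenyl-5-oxo-1,3-dioxolan-4-yl]-N-methoxy-N-methylacetamide
Conditions: Burgess reagent (2 equiv), toluene, 60 °C
Reagents that add atoms: none
Why: Burgess dehydration (syn-elimination of the sulfamate ester); the carbinol carbon has β-hydrogens only on its methyl group because the other neighbour is quaternary, so the terminal vinyl group is the only alkene that can form and both carbinol epimers converge.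

Step 5
Reactants: 8 2-[(2S,4R)-2-tert-butyl-4-ethenyl-5-oxo-1,3-dioxolan-4-yl]-N-methoxy-N-methylacetamide
Product: 9 2-(trimethylsilyl)ethyl (2R)-2-hydroxy-2-{2-[methoxy(methyl)amino]-2-oxoethyl}but-3-enoate
Conditions: Me3SiCH2CH2OH (5 equiv), NaH (0.3 equiv), THF, 0 °C
Reagents that add atoms: 2-(trimethylsilyl)ethanol (C[Si](C)(C)CCO)
Why: Alkoxide-catalysed alcoholysis of the dioxolanone: addition to the ring carbonyl, loss of pivalaldehyde from the hemiacetal alkoxide and proton transfer regenerate the nucleophile; the C–O bond at the stereocentre is not broken.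

Step 6
Reactants: 10 5-bromo-2-methylpent-2-ene
Product: 11 (2E)-5-bromo-2-methylpent-2-en-1-ol
Conditions: SeO2 (0.5 equiv), t-BuOOH (2 equiv), salicylic acid (cat.), CH2Cl2, 0 °C → rt
Reagents that add atoms: selenium dioxide (O=[Se]=O) as oxygen carrier; tert-butyl hydroperoxide (CC(C)(C)OO) as terminal oxygen source
Why: Selenium dioxide allylic oxidation (ene reaction, then [2,3]-sigmatropic shift); trisubstituted gem-dimethyl alkenes are hydroxylated at the methyl group trans to the chain, which fixes the E geometry.

Step 7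
Reactants: 11 (2E)-5-bromo-2-methylpent-2-en-1-ol
Product: 12 {[(2E)-5-bromo-2-methylpent-2-en-1-yl]oxy}(tert-butyl)dimethylsilane
Conditions: t-BuMe2SiCl, imidazole, CH2Cl2, 0 °C → rt
Reagents that add atoms: tert-butyldimethylsilyl chloride (CC(C)(C)[Si](C)(C)Cl)
Why: Standard silylation of a primary alcohol; the silyl ether is inert to magnesium and to the later basic and palladium steps.

Step 8
Reactants: 12 {[(2E)-5-bromo-2-methylpent-2-en-1-yl]oxy}(tert-butyl)dimethylsilane; 13 propargyl alcohol
Product: 16 (2Z,5E)-7-[(tert-butyldimethylsilyl)oxy]-2-(iodomethylidene)-6-methylhept-5-en-1-ol, via Grignard reagent 14 (not isolated), via cyclic vinylmagnesium alkoxide 15 (not isolated)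
Conditions: 12, Mg, THF, 40 °C; separately 13 (1.5 equiv), EtMgBr (1.5 equiv), THF/Et2O, 0 °C; combine, CuI (0.15 equiv), rt; then I2, −40 → 0 °C
Reagents that add atoms: iodine (II)
Why: Copper-catalysed anti-carbomagnesiation of propargyl alcohol, then iodinolysis: the magnesium alkoxide directs the alkyl group to the internal alkyne carbon and magnesium to the terminal carbon cis to the CH2O group (chelate 15), and iodine replaces magnesium with retention to give the Z-iodoalkene; the O–H is removed beforehand with EtMgBr so that 14 is not spent as a base.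

Step 9
Reactants: 16 (2Z,5E)-7-[(tert-butyldimethylsilyl)oxy]-2-(iodomethylidene)-6-methylhept-5-en-1-ol
Product: 17 {[(2E,6Z)-6-(bromomethyl)-7-iodo-2-methylhepta-2,6-dien-1-yl]oxy}(tert-butyl)dimethylsilane
Conditions: CBr4, PPh3, CH2Cl2, 0 °C
Reagents that add atoms: carbon tetrabromide (BrC(Br)(Br)Br)
Why: Appel bromination by SN2 displacement at the primary allylic carbon under neutral conditions, which should leave the silyl ether and both alkene geometries unchanged.

Step 10
Reactants: 9 2-(trimethylsilyl)ethyl (2R)-2-hydroxy-2-{2-[methoxy(methyl)amino]-2-oxoethyl}but-3-enoate; 17 {[(2E,6Z)-6-(bromomethyl)-7-iodo-2-methylhepta-2,6-dien-1-yl]oxy}(tert-butyl)dimethylsilane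
Product: 19 2-(trimethylsilyl)ethyl (2R)-2-({(2Z,5E)-7-[(tert-butyldimethylsilyl)oxy]-2-(iodomethylidene)-6-methylhept-5-en-1-yl}oxy)-2-{2-[methoxy(methyl)amino]-2-oxoethyl}but-3-enoate, via sodium alkoxide 18 (not isolated)
Conditions: NaH (1.2 equiv), DMF, −20 °C; 17 (1.3 equiv), n-Bu4NI (0.1 equiv), −20 → 0 °C
Reagents that add atoms: none
Why: Williamson etherification of a tertiary α-hydroxy ester alkoxide with a primary allylic bromide under iodide catalysis; SN2 at C7 leaves the stereocentre and the iodoalkene untouched, and low temperature with an amide (not a ketone) β to the alkoxide should hold back retro-aldol cleavage.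

Step 11
Reactants: 19 2-(trimethylsilyl)ethyl (2R)-2-({(2Z,5E)-7-[(tert-butyldimethylsilyl)oxy]-2-(iodomethylidene)-6-methylhept-5-en-1-yl}oxy)-2-{2-[methoxy(methyl)amino]-2-oxoethyl}but-3-enoate
Product: 21 2-(trimethylsilyl)ethyl (2S)-6-[(3E)-5-[(tert-butyldimethylsilyl)oxy]-4-methylpent-3-en-1-yl]-2-{2-[methoxy(methyl)amino]-2-oxoethyl}-2,3,4,7-tetrahydrooxepine-2-carboxylate, via B-alkyl-9-BBN 20 (not isolated)
Conditions: 9-BBN (1.6 equiv), THF, 0 °C → rt; then slow addition to PdCl2(dppf) (0.1 equiv), AsPh3 (0.2 equiv), Cs2CO3 (3 equiv), DMF/THF/H2O, 50 °C, final 0.002 M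
Reagents that add atoms: none
Why: Hydroboration followed by a B-alkyl Suzuki–Miyaura coupling run as a ring closure. 9-BBN should add to the monosubstituted vinyl group much faster than to either trisubstituted alkene or the amide and place boron on the terminal carbon C4, which also keeps boron away from the carbon next to O1-bearing C2 where elimination would threaten. Zerovalent palladium formed from PdCl2(dppf) inserts into the C5–I bond with retention of the Z geometry, the base turns the alkylborane into a borate, the primary alkyl group passes to palladium, and reductive elimination forms C4–C5. The closest known reaction type is the intramolecular B-alkyl Suzuki–Miyaura coupling of haloalkenyl boranes used for five- and six-membered rings and macrocycles; the seven-membered cyclic ether is an extension in ring size only. The oxepine closes by C(sp3)–C(sp2) reductive elimination from an eight-membered alkyl(alkenyl)palladium intermediate, with both carbons of the former iodoalkene inside the ring. No stereocentre is formed; C2 is untouched and changes from R to S only because the saturated chain ranks below the amide arm. The step needs chemoselective hydroboration, secured by the steric difference between the alkenes, and ring closure in preference to chain growth, secured by slow addition into a dilute catalyst solution; the ring-alkene geometry cannot drift because the double bond is not made here, and the cis relation of C7 and iodine brings the reacting ends together.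

Step 12
Reactants: 22 hydroquinone
Product: 23 1,4-bis(methoxymethoxy)benzene
Conditions: MeOCH2Cl (2.5 equiv), i-Pr2NEt (3 equiv), CH2Cl2, 0 °C → rt
Reagents that add atoms: chloromethyl methyl ether (COCCl)
Why: Standard O-alkylation of a phenol to the methoxymethyl ether, which both protects the hydroquinone and directs the lithiation of step 13.

Step 13
Reactants: 21 2-(trimethylsilyl)ethyl (2S)-6-[(3E)-5-[(tert-butyldimethylsilyl)oxy]-4-methylpent-3-en-1-yl]-2-{2-[methoxy(methyl)amino]-2-oxoethyl}-2,3,4,7-tetrahydrooxepine-2-carboxylate; 23 1,4-bis(methoxymethoxy)benzene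
Product: 25 2-(trimethylsilyl)ethyl (2S)-2-{2-[2,5-bis(methoxymethoxy)phenyl]-2-oxoethyl}-6-[(3E)-5-[(tert-butyldimethylsilyl)oxy]-4-methylpent-3-en-1-yl]-2,3,4,7-tetrahydrooxepine-2-carboxylate, via aryllithium 24 (not isolated)
Conditions: 23 (1.6 equiv), n-BuLi (1.5 equiv), THF, 0 °C; then 21, −78 °C; sat. NH4Cl
Reagents that add atoms: none
Why: Directed ortho-lithiation and Weinreb ketone synthesis: the chelated tetrahedral adduct survives until work-up and prevents over-addition, and at −78 °C the amide should react in preference to the ester on the quaternary carbon.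

Step 14
Reactants: 25 2-(trimethylsilyl)ethyl (2S)-2-{2-[2,5-bis(methoxymethoxy)phenyl]-2-oxoethyl}-6-[(3E)-5-[(tert-butyldimethylsilyl)oxy]-4-methylpent-3-en-1-yl]-2,3,4,7-tetrahydrooxepine-2-carboxylate
Product: 26 2-(trimethylsilyl)ethyl (2S)-2-{2-[2,5-bis(methoxymethoxy)phenyl]-2-oxoethyl}-6-[(3E)-5-hydroxy-4-methylpent-3-en-1-yl]-2,3,4,7-tetrahydrooxepine-2-carboxylate
Conditions: HF·pyridine, pyridine, THF, 0 °C → rt
Reagents that add atoms: none
Why: Fluoride cleavage of a primary silyl ether under buffered, weakly acidic conditions, which should leave the 2-(trimethylsilyl)ethyl ester, the acetal ethers and the β-alkoxy ketone intact.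

Step 15
Reactants: 26 2-(trimethylsilyl)ethyl (2S)-2-{2-[2,5-bis(methoxymethoxy)phenyl]-2-oxoethyl}-6-[(3E)-5-hydroxy-4-methylpent-3-en-1-yl]-2,3,4,7-tetrahydrooxepine-2-carboxylate; 27 p-coumaric acid
Product: 28 2-(trimethylsilyl)ethyl (2S)-2-{2-[2,5-bis(methoxymethoxy)phenyl]-2-oxoethyl}-6-[(3E)-5-{[(2E)-3-(4-hydroxyphenyl)prop-2-enoyl]oxy}-4-methylpent-3-en-1-yl]-2,3,4,7-tetrahydrooxepine-2-carboxylate
Conditions: PPh3, DIAD, THF, 0 °C → rt
Reagents that add atoms: none
Why: Mitsunobu esterification: the carboxylic acid is several pKa units more acidic than the phenol, so it alone protonates the betaine and the carboxylate displaces the alkoxyphosphonium group at the primary allylic carbon without phenol protection.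

Step 16
Reactants: 28 2-(trimethylsilyl)ethyl (2S)-2-{2-[2,5-bis(methoxymethoxy)phenyl]-2-oxoethyl}-6-[(3E)-5-{[(2E)-3-(4-hydroxyphenyl)prop-2-enoyl]oxy}-4-methylpent-3-en-1-yl]-2,3,4,7-tetrahydrooxepine-2-carboxylate
Product: 29 (2S)-2-{2-[2,5-bis(methoxymethoxy)phenyl]-2-oxoethyl}-6-[(3E)-5-{[(2E)-3-(4-hydroxyphenyl)prop-2-enoyl]oxy}-4-methylpent-3-en-1-yl]-2,3,4,7-tetrahydrooxepine-2-carboxylic acid
Conditions: n-Bu4NF (3 equiv), THF, 0 °C → rt; 0.1 M HCl work-up
Reagents that add atoms: none
Why: Fluoride-induced fragmentation of the 2-(trimethylsilyl)ethyl ester (attack at silicon, loss of ethylene); it is run while the hydroquinone is still protected so that no free hydroquinone meets the basic fluoride.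

Step 17
Reactants: 29 (2S)-2-{2-[2,5-bis(methoxymethoxy)phenyl]-2-oxoethyl}-6-[(3E)-5-{[(2E)-3-(4-hydroxyphenyl)prop-2-enoyl]oxy}-4-methylpent-3-en-1-yl]-2,3,4,7-tetrahydrooxepine-2-carboxylic acid
Product: 30 (2S)-2-[2-(2,5-dihydroxyphenyl)-2-oxoethyl]-6-[(3E)-5-{[(2E)-3-(4-hydroxyphenyl)prop-2-enoyl]oxy}-4-methylpent-3-en-1-yl]-2,3,4,7-tetrahydrooxepine-2-carboxylic acid
Conditions: ZnBr2 (3 equiv), n-PrSH (6 equiv), CH2Cl2, 0 °C, argon
Reagents that add atoms: none
Why: Lewis acid-assisted cleavage of aryl methoxymethyl ethers with a thiol as trap for the methoxymethyl cation; the mild, non-basic, brief conditions should spare the allylic ester, the allylic ether and the β-alkoxy ketone, and the thiol keeps the electron-rich ring from being hydroxymethylated.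

## Compound list

1 | L-malic acid, (2S)-2-hydroxybutanedioic acid | O[C@@H](CC(=O)O)C(=O)O | starting material
2 | 2-[(2S,4S)-2-tert-butyl-5-oxo-1,3-dioxolan-4-yl]acetic acid | O1[C@@H](CC(=O)O)C(=O)O[C@H]1C(C)(C)C | intermediate
3 | 2-[(2S,4S)-2-tert-butyl-5-oxo-1,3-dioxolan-4-yl]acetyl chloride (not isolated) | O1[C@@H](CC(=O)Cl)C(=O)O[C@H]1C(C)(C)C | intermediate
4 | 2-[(2S,4S)-2-tert-butyl-5-oxo-1,3-dioxolan-4-yl]-N-methoxy-N-methylacetamide | O1[C@@H](CC(=O)N(C)OC)C(=O)O[C@H]1C(C)(C)C | intermediate
5 | acetaldehyde | CC=O | starting material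
6 | lithium (2S)-2-tert-butyl-5-{2-[methoxy(methyl)amino]-2-oxoethyl}-2H-1,3-dioxol-4-olate (not isolated) | O1C(CC(=O)N(C)OC)=C(O[Li])O[C@H]1C(C)(C)C | intermediate
7 | 2-[(2S,4R)-2-tert-butyl-4-(1-hydroxyethyl)-5-oxo-1,3-dioxolan-4-yl]-N-methoxy-N-methylacetamide (carbinol epimers) | O1[C@@](C(C)O)(CC(=O)N(C)OC)C(=O)O[C@H]1C(C)(C)C | intermediate
8 | 2-[(2S,4R)-2-tert-butyl-4-ethenyl-5-oxo-1,3-dioxolan-4-yl]-N-methoxy-N-methylacetamide | O1[C@@](C=C)(CC(=O)N(C)OC)C(=O)O[C@H]1C(C)(C)C | intermediate
9 | 2-(trimethylsilyl)ethyl (2R)-2-hydroxy-2-{2-[methoxy(methyl)amino]-2-oxoethyl}but-3-enoate | C=C[C@](CC(=O)N(C)OC)(C(=O)OCC[Si](C)(C)C)O | intermediate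
10 | 5-bromo-2-methylpent-2-ene | CC(C)=CCCBr | starting material
11 | (2E)-5-bromo-2-methylpent-2-en-1-ol | C/C(=C\CCBr)CO | intermediate
12 | {[(2E)-5-bromo-2-methylpent-2-en-1-yl]oxy}(tert-butyl)dimethylsilane | C/C(=C\CCBr)CO[Si](C)(C)C(C)(C)C | intermediate
13 | propargyl alcohol (prop-2-yn-1-ol) | C#CCO | starting material
14 | {(3E)-5-[(tert-butyldimethylsilyl)oxy]-4-methylpent-3-en-1-yl}magnesium bromide (not isolated) | C/C(=C\CC[Mg]Br)CO[Si](C)(C)C(C)(C)C | intermediate
15 | 4-{(3E)-5-[(tert-butyldimethylsilyl)oxy]-4-methylpent-3-en-1-yl}-2,5-dihydro-1,2-oxamagnesole, the cyclic vinylmagnesium alkoxide (not isolated) | C/C(=C\CCC1=C[Mg]OC1)CO[Si](C)(C)C(C)(C)C | intermediate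
16 | (2Z,5E)-7-[(tert-butyldimethylsilyl)oxy]-2-(iodomethylidene)-6-methylhept-5-en-1-ol | OC/C(=C\I)CC/C=C(\C)CO[Si](C)(C)C(C)(C)C | intermediate
17 | {[(2E,6Z)-6-(bromomethyl)-7-iodo-2-methylhepta-2,6-dien-1-yl]oxy}(tert-butyl)dimethylsilane | BrC/C(=C\I)CC/C=C(\C)CO[Si](C)(C)C(C)(C)C | intermediate
18 | sodium alkoxide of 9 (not isolated) | C=C[C@](CC(=O)N(C)OC)(C(=O)OCC[Si](C)(C)C)[O-].[Na+] | intermediate
19 | 2-(trimethylsilyl)ethyl (2R)-2-({(2Z,5E)-7-[(tert-butyldimethylsilyl)oxy]-2-(iodomethylidene)-6-methylhept-5-en-1-yl}oxy)-2-{2-[methoxy(methyl)amino]-2-oxoethyl}but-3-enoate | C=C[C@](CC(=O)N(C)OC)(C(=O)OCC[Si](C)(C)C)OC/C(=C\I)CC/C=C(\C)CO[Si](C)(C)C(C)(C)C | intermediate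
20 | 2-(trimethylsilyl)ethyl (2S)-4-(9-borabicyclo[3.3.1]nonan-9-yl)-2-({(2Z,5E)-7-[(tert-butyldimethylsilyl)oxy]-2-(iodomethylidene)-6-methylhept-5-en-1-yl}oxy)-2-{2-[methoxy(methyl)amino]-2-oxoethyl}butanoate (not isolated) | B1(C2CCCC1CCC2)CC[C@](CC(=O)N(C)OC)(C(=O)OCC[Si](C)(C)C)OC/C(=C\I)CC/C=C(\C)CO[Si](C)(C)C(C)(C)C | intermediate
21 | 2-(trimethylsilyl)ethyl (2S)-6-[(3E)-5-[(tert-butyldimethylsilyl)oxy]-4-methylpent-3-en-1-yl]-2-{2-[methoxy(methyl)amino]-2-oxoethyl}-2,3,4,7-tetrahydrooxepine-2-carboxylate | C/C(=C\CCC1=CCC[C@](CC(=O)N(C)OC)(C(=O)OCC[Si](C)(C)C)OC1)CO[Si](C)(C)C(C)(C)C | intermediate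
22 | hydroquinone (benzene-1,4-diol) | Oc1ccc(O)cc1 | starting material
23 | 1,4-bis(methoxymethoxy)benzene | COCOc1ccc(OCOC)cc1 | intermediate
24 | [2,5-bis(methoxymethoxy)phenyl]lithium (not isolated) | [Li]c1cc(OCOC)ccc1OCOC | intermediate
25 | 2-(trimethylsilyl)ethyl (2S)-2-{2-[2,5-bis(methoxymethoxy)phenyl]-2-oxoethyl}-6-[(3E)-5-[(tert-butyldimethylsilyl)oxy]-4-methylpent-3-en-1-yl]-2,3,4,7-tetrahydrooxepine-2-carboxylate | C/C(=C\CCC1=CCC[C@](CC(=O)c2cc(OCOC)ccc2OCOC)(C(=O)OCC[Si](C)(C)C)OC1)CO[Si](C)(C)C(C)(C)C | intermediate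
26 | 2-(trimethylsilyl)ethyl (2S)-2-{2-[2,5-bis(methoxymethoxy)phenyl]-2-oxoethyl}-6-[(3E)-5-hydroxy-4-methylpent-3-en-1-yl]-2,3,4,7-tetrahydrooxepine-2-carboxylate | C/C(=C\CCC1=CCC[C@](CC(=O)c2cc(OCOC)ccc2OCOC)(C(=O)OCC[Si](C)(C)C)OC1)CO | intermediate
27 | p-coumaric acid, (2E)-3-(4-hydroxyphenyl)prop-2-enoic acid | OC(=O)/C=C/c1ccc(O)cc1 | starting material
28 | 2-(trimethylsilyl)ethyl (2S)-2-{2-[2,5-bis(methoxymethoxy)phenyl]-2-oxoethyl}-6-[(3E)-5-{[(2E)-3-(4-hydroxyphenyl)prop-2-enoyl]oxy}-4-methylpent-3-en-1-yl]-2,3,4,7-tetrahydrooxepine-2-carboxylate | C/C(=C\CCC1=CCC[C@](CC(=O)c2cc(OCOC)ccc2OCOC)(C(=O)OCC[Si](C)(C)C)OC1)COC(=O)/C=C/c1ccc(O)cc1 | intermediate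
29 | (2S)-2-{2-[2,5-bis(methoxymethoxy)phenyl]-2-oxoethyl}-6-[(3E)-5-{[(2E)-3-(4-hydroxyphenyl)prop-2-enoyl]oxy}-4-methylpent-3-en-1-yl]-2,3,4,7-tetrahydrooxepine-2-carboxylic acid | C/C(=C\CCC1=CCC[C@](CC(=O)c2cc(OCOC)ccc2OCOC)(C(=O)O)OC1)COC(=O)/C=C/c1ccc(O)cc1 | intermediate
30 | (2S)-2-[2-(2,5-dihydroxyphenyl)-2-oxoethyl]-6-[(3E)-5-{[(2E)-3-(4-hydroxyphenyl)prop-2-enoyl]oxy}-4-methylpent-3-en-1-yl]-2,3,4,7-tetrahydrooxepine-2-carboxylic acid | C/C(=C\CCC1=CCC[C@](CC(=O)c2cc(O)ccc2O)(C(=O)O)OC1)COC(=O)/C=C/c1ccc(O)cc1 | target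

## Step count and least certain steps

Total: 17 steps. Longest linear sequence: 12 steps (steps 1–5, 10, 11, 13–17). The iodide fragment (steps 6–9) and the aryl piece (step 12) are made in parallel.

**Step 11 (key step).** Ring closure through an eight-membered palladium intermediate may be slow. Chain growth between two molecules, loss of iodine from the alkenylpalladium species by reduction, or protodeboronation of the alkylborane can then overtake it, and the aqueous base can begin to hydrolyse the ester. Fallback by ring-closing metathesis, setting out from 9 and 12 and returning at 21: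
- Alcohol 9 is hydroborated with 9-BBN and coupled intermolecularly with vinyl bromide (PdCl2(dppf), K3PO4) to give 2-(trimethylsilyl)ethyl (2S)-2-hydroxy-2-{2-[methoxy(methyl)amino]-2-oxoethyl}hex-5-enoate F1.
- The carbomagnesiation of step 8 is quenched with water instead of iodine to give (5E)-7-[(tert-butyldimethylsilyl)oxy]-6-methyl-2-methylidenehept-5-en-1-ol F2.
- Appel bromination converts it into {[(2E)-6-(bromomethyl)-2-methylhepta-2,6-dien-1-yl]oxy}(tert-butyl)dimethylsilane F3.
- Etherification of F1 with F3 as in step 10 gives 2-(trimethylsilyl)ethyl (2S)-2-({(5E)-7-[(tert-butyldimethylsilyl)oxy]-6-methyl-2-methylidenehept-5-en-1-yl}oxy)-2-{2-[methoxy(methyl)amino]-2-oxoethyl}hex-5-enoate F4.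
- Ring-closing metathesis of F4 with second-generation Grubbs catalyst forms C5=C6 and gives 21.

**Step 3.** Deprotonation may occur in part at the amide α-methylene instead of the ring carbon, which would open the dioxolanone by β-elimination, and the lithium aldolate may cyclise onto the amide if the mixture warms. Fallback, setting out from acid 2 and returning at 8 (it also bypasses step 4):
- The dianion of 2 (2 equiv LiN(SiMe3)2) is alkylated with allyl bromide, anti to the tert-butyl group, to give 2-[(2S,4S)-2-tert-butyl-5-oxo-4-(prop-2-en-1-yl)-1,3-dioxolan-4-yl]acetic acid F5.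
- Amidation as in step 2 gives 2-[(2S,4S)-2-tert-butyl-5-oxo-4-(prop-2-en-1-yl)-1,3-dioxolan-4-yl]-N-methoxy-N-methylacetamide F6.
- Alkene isomerisation with RuHCl(CO)(PPh3)3 gives 2-[(2S,4R)-2-tert-butyl-5-oxo-4-[(1E)-prop-1-en-1-yl]-1,3-dioxolan-4-yl]-N-methoxy-N-methylacetamide F7.
- Ethenolysis with second-generation Hoveyda–Grubbs catalyst under ethylene shortens the propenyl group to the vinyl group of 8.

**Step 4.** On heating, displacement of the activated hydroxyl by the neighbouring amide oxygen (lactone formation) or retro-aldol cleavage may compete with the syn-elimination. Fallback through a vinyl cation equivalent, setting out from 4 and returning at 8: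
- Enolate 6 is added to (phenylselanyl)acetaldehyde F8, prepared separately, to give 2-[(2S,4R)-2-tert-butyl-4-[1-hydroxy-2-(phenylselanyl)ethyl]-5-oxo-1,3-dioxolan-4-yl]-N-methoxy-N-methylacetamide F9.
- MsCl and Et3N at 0 °C convert F9 into 8 by loss of the hydroxyl and the selenium group through a seleniranium ion.

**Step 10.** Alkylation of the hindered tertiary alkoxide may be slow enough for retro-aldol fragmentation or base-induced elimination to take over. Fallback under acid catalysis, setting out from 16 and 9 and returning at 19: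
- Alcohol 16 is converted with Cl3CCN and catalytic DBU into (2Z,5E)-7-[(tert-butyldimethylsilyl)oxy]-2-(iodomethylidene)-6-methylhept-5-en-1-yl 2,2,2-trichloroethanimidate F10.
- F10 alkylates 9 under catalytic Me3SiOTf at −20 °C, without ever forming the alkoxide.

**Step 13.** The aryllithium may attack the ester, or act as a base at the amide α-methylene, which would expel O1 and open the ring. Fallback in three steps, setting out from 21 and returning at 25:
- Cp2Zr(H)Cl reduces the amide selectively to 2-(trimethylsilyl)ethyl (2S)-6-[(3E)-5-[(tert-butyldimethylsilyl)oxy]-4-methylpent-3-en-1-yl]-2-(2-oxoethyl)-2,3,4,7-tetrahydrooxepine-2-carboxylate F11.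
- The less basic arylcerium reagent from 24 and CeCl3 adds to give 2-(trimethylsilyl)ethyl (2S)-2-{2-[2,5-bis(methoxymethoxy)phenyl]-2-hydroxyethyl}-6-[(3E)-5-[(tert-butyldimethylsilyl)oxy]-4-methylpent-3-en-1-yl]-2,3,4,7-tetrahydrooxepine-2-carboxylate F12 as a mixture of carbinol epimers.
- Dess–Martin periodinane oxidises F12 to 25.

## Further compounds

F1 | step 11 | 2-(trimethylsilyl)ethyl (2S)-2-hydroxy-2-{2-[methoxy(methyl)amino]-2-oxoethyl}hex-5-enoate | C=CCC[C@](CC(=O)N(C)OC)(C(=O)OCC[Si](C)(C)C)O
F2 | step 11 | (5E)-7-[(tert-butyldimethylsilyl)oxy]-6-methyl-2-methylidenehept-5-en-1-ol | C=C(CO)CC/C=C(\C)CO[Si](C)(C)C(C)(C)C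
F3 | step 11 | {[(2E)-6-(bromomethyl)-2-methylhepta-2,6-dien-1-yl]oxy}(tert-butyl)dimethylsilane | C=C(CBr)CC/C=C(\C)CO[Si](C)(C)C(C)(C)C
F4 | step 11 | 2-(trimethylsilyl)ethyl (2S)-2-({(5E)-7-[(tert-butyldimethylsilyl)oxy]-6-methyl-2-methylidenehept-5-en-1-yl}oxy)-2-{2-[methoxy(methyl)amino]-2-oxoethyl}hex-5-enoate | C=CCC[C@](CC(=O)N(C)OC)(C(=O)OCC[Si](C)(C)C)OCC(=C)CC/C=C(\C)CO[Si](C)(C)C(C)(C)C
F5 | step 3 | 2-[(2S,4S)-2-tert-butyl-5-oxo-4-(prop-2-en-1-yl)-1,3-dioxolan-4-yl]acetic acid | O1[C@@](CC=C)(CC(=O)O)C(=O)O[C@H]1C(C)(C)C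
F6 | step 3 | 2-[(2S,4S)-2-tert-butyl-5-oxo-4-(prop-2-en-1-yl)-1,3-dioxolan-4-yl]-N-methoxy-N-methylacetamide | O1[C@@](CC=C)(CC(=O)N(C)OC)C(=O)O[C@H]1C(C)(C)C
F7 | step 3 | 2-[(2S,4R)-2-tert-butyl-5-oxo-4-[(1E)-prop-1-en-1-yl]-1,3-dioxolan-4-yl]-N-methoxy-N-methylacetamide | O1[C@@](/C=C/C)(CC(=O)N(C)OC)C(=O)O[C@H]1C(C)(C)C
F8 | step 4 | (phenylselanyl)acetaldehyde | O=CC[Se]c1ccccc1
F9 | step 4 | 2-[(2S,4R)-2-tert-butyl-4-[1-hydroxy-2-(phenylselanyl)ethyl]-5-oxo-1,3-dioxolan-4-yl]-N-methoxy-N-methylacetamide | O1[C@@](C(O)C[Se]c2ccccc2)(CC(=O)N(C)OC)C(=O)O[C@H]1C(C)(C)C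
F10 | step 10 | (2Z,5E)-7-[(tert-butyldimethylsilyl)oxy]-2-(iodomethylidene)-6-methylhept-5-en-1-yl 2,2,2-trichloroethanimidate | N=C(OC/C(=C\I)CC/C=C(\C)CO[Si](C)(C)C(C)(C)C)C(Cl)(Cl)Cl
F11 | step 13 | 2-(trimethylsilyl)ethyl (2S)-6-[(3E)-5-[(tert-butyldimethylsilyl)oxy]-4-methylpent-3-en-1-yl]-2-(2-oxoethyl)-2,3,4,7-tetrahydrooxepine-2-carboxylate | C/C(=C\CCC1=CCC[C@](CC=O)(C(=O)OCC[Si](C)(C)C)OC1)CO[Si](C)(C)C(C)(C)C
F12 | step 13 | 2-(trimethylsilyl)ethyl (2S)-2-{2-[2,5-bis(methoxymethoxy)phenyl]-2-hydroxyethyl}-6-[(3E)-5-[(tert-butyldimethylsilyl)oxy]-4-methylpent-3-en-1-yl]-2,3,4,7-tetrahydrooxepine-2-carboxylate | C/C(=C\CCC1=CCC[C@](CC(O)c2cc(OCOC)ccc2OCOC)(C(=O)OCC[Si](C)(C)C)OC1)CO[Si](C)(C)C(C)(C)C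
A1 | alternative 1 | 2-(trimethylsilyl)ethyl (2S)-6-[(3E)-5-{[(2E)-3-{4-[(tert-butyldimethylsilyl)oxy]phenyl}prop-2-enoyl]oxy}-4-methylpent-3-en-1-yl]-2-(2-oxobut-3-yn-1-yl)-2,3,4,7-tetrahydrooxepine-2-carboxylate | C/C(=C\CCC1=CCC[C@](CC(=O)C#C)(C(=O)OCC[Si](C)(C)C)OC1)COC(=O)/C=C/c1ccc(O[Si](C)(C)C(C)(C)C)cc1
A2 | alternative 1 | 2-methoxyfuran | COc1ccco1
A3 | alternative 1 | 2-(trimethylsilyl)ethyl (2S)-6-[(3E)-5-{[(2E)-3-{4-[(tert-butyldimethylsilyl)oxy]phenyl}prop-2-enoyl]oxy}-4-methylpent-3-en-1-yl]-2-[2-(5-hydroxy-2-methoxyphenyl)-2-oxoethyl]-2,3,4,7-tetrahydrooxepine-2-carboxylate | C/C(=C\CCC1=CCC[C@](CC(=O)c2cc(O)ccc2OC)(C(=O)OCC[Si](C)(C)C)OC1)COC(=O)/C=C/c1ccc(O[Si](C)(C)C(C)(C)C)cc1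
A4 | alternative 2 | 2,2,2-trichloroethyl (2S,5Z,9E)-11-{[(2E)-3-{4-[(tert-butyldimethylsilyl)oxy]phenyl}prop-2-enoyl]oxy}-2-[2-(ethylsulfanyl)-2-oxoethyl]-2-[(2-methoxyethoxy)methoxy]-10-methyl-6-(trimethylsilyl)undeca-5,9-dienoate | C/C(=C\CC/C(=C/CC[C@](CC(=O)SCC)(C(=O)OCC(Cl)(Cl)Cl)OCOCCOC)[Si](C)(C)C)COC(=O)/C=C/c1ccc(O[Si](C)(C)C(C)(C)C)cc1
A5 | alternative 2 | 2,2,2-trichloroethyl (2S)-6-[(3E)-5-{[(2E)-3-{4-[(tert-butyldimethylsilyl)oxy]phenyl}prop-2-enoyl]oxy}-4-methylpent-3-en-1-yl]-2-[2-(ethylsulfanyl)-2-oxoethyl]-2,3,4,7-tetrahydrooxepine-2-carboxylate | C/C(=C\CCC1=CCC[C@](CC(=O)SCC)(C(=O)OCC(Cl)(Cl)Cl)OC1)COC(=O)/C=C/c1ccc(O[Si](C)(C)C(C)(C)C)cc1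
A6 | alternative 3 | 2-(trimethylsilyl)ethyl (2S)-2-{2-[methoxy(methyl)amino]-2-oxoethyl}-3,4-dihydro-2H-pyran-2-carboxylate | C1=CCC[C@](CC(=O)N(C)OC)(C(=O)OCC[Si](C)(C)C)O1
A7 | alternative 3 | 2-(trimethylsilyl)ethyl (2S)-6-bromo-7-methoxy-2-{2-[methoxy(methyl)amino]-2-oxoethyl}-2,3,4,7-tetrahydrooxepine-2-carboxylate (both C7 epimers) | BrC1=CCC[C@](CC(=O)N(C)OC)(C(=O)OCC[Si](C)(C)C)OC1OC
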